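**Assumption:** the given SMILES corresponds to the (2S)-chromene (O > C3 > CH2 > CH3). For the unprecedented enantioselective step 4 the (R)-acid is written; its sense of induction cannot be predicted, so the antipode is used if the first run gives the (R)-chromene.

## Retrosynthetic overview

1. Target 11 ⇐ (S)-chromene 9 by a Schenck ene reaction of singlet oxygen at the distal prenyl olefin, then O–O reduction.
2. 9 ⇐ 3'-geranyl-2',4',5'-trihydroxychalcone 6: two-electron oxidation to geranyl hydroxyquinone 7, tautomerisation to vinyl o-quinone methide 8, and oxa-6π closure under chiral-acid control (sets C2).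
3. 6 ⇐ chalcone 4 + geranyl bromide 5, by C-geranylation at C3' between the 2'- and 4'-OH.
4. 4 ⇐ 2',4',5'-trihydroxyacetophenone 2 + benzaldehyde 3; 2 ⇐ 1,2,4-triacetoxybenzene 1.
5. Ring order: both benzene rings are bought; the pyran ring is the only ring formed (step 4).

## Route

**Step 1**
Reactants: 1 1,2,4-triacetoxybenzene
Product: 2 1-(2,4,5-trihydroxyphenyl)ethan-1-one (2',4',5'-trihydroxyacetophenone)
Conditions: ZnCl2 (fused, 2 equiv), AcOH, reflux, 3 h; then 1 M HCl, 60 °C
Reagents that add atoms: none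
Why: Nencki/Fries conditions move one O-acetyl of 1 to the most activated ring carbon (para to one oxygen, ortho to another) and the two remaining esters are hydrolysed on work-up.

**Step 2**
Reactants: 2 2',4',5'-trihydroxyacetophenone; 3 benzaldehyde
Product: 4 (E)-3-phenyl-1-(2,4,5-trihydroxyphenyl)prop-2-en-1-one (2',4',5'-trihydroxychalcone)
Conditions: PhCHO (1.2 equiv), HCl(g)-saturated EtOH, 0 °C → rt, 24 h, Ar
Reagents that add atoms: none
Why: Acid-catalysed Claisen–Schmidt (crossed aldol) condensation gives the conjugated E-enone under thermodynamic control and avoids the air-sensitive hydroxyquinol phenoxides that a basic condensation would generate.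

**Step 3**
Reactants: 4 2',4',5'-trihydroxychalcone; 5 geranyl bromide
Product: 6 (E)-1-{3-[(2E)-3,7-dimethylocta-2,6-dien-1-yl]-2,4,5-trihydroxyphenyl}-3-phenylprop-2-en-1-one (3'-geranyl-2',4',5'-trihydroxychalcone)
Conditions: KOH (1.1 equiv), degassed H2O, 0 °C → rt, 12 h, Ar; then 1 M HCl; chromatography under Ar (O-geranyl ethers removed)
Reagents that add atoms: none
Why: Claisen-type C-alkylation of the ambident 4'-phenoxide (most acidic OH, para to C=O) in water, where hydrogen bonding shields oxygen; C3' is its only free ortho carbon and SN2 attack keeps the geranyl E-geometry.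

**Step 4**
Reactants: 6 3'-geranyl-2',4',5'-trihydroxychalcone
Product: 9 (E)-1-[(2S)-5,8-dihydroxy-2-methyl-2-(4-methylpent-3-en-1-yl)-2H-chromen-6-yl]-3-phenylprop-2-en-1-one, via 5-[(E)-cinnamoyl]-3-geranyl-2-hydroxy-1,4-benzoquinone 7 (not isolated), via (2Z)-4-[(E)-cinnamoyl]-2-[(2E)-3,7-dimethylocta-2,6-dien-1-ylidene]-3,6-dihydroxycyclohexa-3,5-dien-1-one 8 (not isolated)
Conditions: DDQ (1.00 equiv), PhMe, −20 °C, 15 min, Ar, dark; cold filtration; then (R)-TRIP (10 mol %), PhMe (0.02 M), 0 °C → rt, 24–48 h, dark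
Reagents that add atoms: none
Why: Proposed new method: DDQ oxidises the hydroquinone to quinone 7 far faster than it abstracts hydride, and the chiral phosphoric acid then acts as a bifunctional proton shuttle for vinylogous enolisation of the doubly allylic CH2 of 7 to the vinyl o-quinone methide 8, which is formed hydrogen-bonded to the acid (P–OH to the quinone-methide carbonyl, P=O to a flanking OH) and closes by oxa-6π electrocyclisation onto the non-chelated 4'-oxygen inside the chiral pocket, so the catalyst selects the face of the methyl-bearing terminus and sets C2 as S; the closest known reactions are the racemic amine- or heat-promoted isomerisation of prenylquinones to chromenols, the DDQ cyclisation of o-prenylphenols, and chiral phosphoric acid/N-triflylphosphoramide-controlled additions and cyclisations of o-quinone methides that give 2-substituted 2H-chromenes enantioselectively.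

**Step 5**
Reactants: 9 (S)-chromene chalcone
Product: 11 (E)-1-[(2S)-5,8-dihydroxy-2-[(2E)-4-hydroxy-4-methylpent-2-en-1-yl]-2-methyl-2H-chromen-6-yl]-3-phenylprop-2-en-1-one (target), via (E)-1-[(2S)-2-[(2E)-4-hydroperoxy-4-methylpent-2-en-1-yl]-5,8-dihydroxy-2-methyl-2H-chromen-6-yl]-3-phenylprop-2-en-1-one 10 (not isolated)
Conditions: O2 (1 atm), TPP (1 mol %), CH2Cl2, −20 °C, LED λ ≥ 590 nm; then PPh3 (1.2 equiv), −20 °C → rt; chromatography (secondary allylic alcohol regioisomer removed)
Reagents that add atoms: dioxygen, O=O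
Why: Schenck ene reaction at the only electron-rich alkene with allylic hydrogens (the chromene C3=C4 has none, the enone is electron-poor); abstraction of a side-chain CH2 hydrogen gives the tertiary hydroperoxide with an E-olefin, PPh3 reduces O–O, and long-wavelength light leaves the chalcone geometry and the C2 stereocentre (no photochemical ring opening) untouched.

## Compound list

1 | 1,2,4-triacetoxybenzene | CC(=O)Oc1ccc(OC(C)=O)c(OC(C)=O)c1 | starting material
2 | 1-(2,4,5-trihydroxyphenyl)ethan-1-one | CC(=O)c1cc(O)c(O)cc1O | intermediate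
3 | benzaldehyde | O=Cc1ccccc1 | starting material
4 | (E)-3-phenyl-1-(2,4,5-trihydroxyphenyl)prop-2-en-1-one | O=C(/C=C/c1ccccc1)c1cc(O)c(O)cc1O | intermediate
5 | geranyl bromide, (2E)-1-bromo-3,7-dimethylocta-2,6-diene | CC(C)=CCC/C(C)=C/CBr | starting material
6 | (E)-1-{3-[(2E)-3,7-dimethylocta-2,6-dien-1-yl]-2,4,5-trihydroxyphenyl}-3-phenylprop-2-en-1-one | O=C(/C=C/c1ccccc1)c1cc(O)c(O)c(C/C=C(\C)CCC=C(C)C)c1O | intermediate
7 | 5-[(E)-cinnamoyl]-3-[(2E)-3,7-dimethylocta-2,6-dien-1-yl]-2-hydroxy-1,4-benzoquinone | O=C(/C=C/c1ccccc1)C1=CC(=O)C(O)=C(C/C=C(\C)CCC=C(C)C)C1=O | intermediate (not isolated)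
8 | (2Z)-4-[(E)-cinnamoyl]-2-[(2E)-3,7-dimethylocta-2,6-dien-1-ylidene]-3,6-dihydroxycyclohexa-3,5-dien-1-one | O=C(/C=C/c1ccccc1)C1=C(O)/C(=C/C=C(\C)CCC=C(C)C)C(=O)C(O)=C1 | intermediate (not isolated)
9 | (E)-1-[(2S)-5,8-dihydroxy-2-methyl-2-(4-methylpent-3-en-1-yl)-2H-chromen-6-yl]-3-phenylprop-2-en-1-one | CC(C)=CCC[C@@]1(C)C=Cc2c(O)c(C(=O)/C=C/c3ccccc3)cc(O)c2O1 | intermediate
10 | (E)-1-[(2S)-2-[(2E)-4-hydroperoxy-4-methylpent-2-en-1-yl]-5,8-dihydroxy-2-methyl-2H-chromen-6-yl]-3-phenylprop-2-en-1-one | CC(C)(OO)/C=C/C[C@@]1(C)C=Cc2c(O)c(C(=O)/C=C/c3ccccc3)cc(O)c2O1 | intermediate (not isolated)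
11 | (E)-1-[(2S)-5,8-dihydroxy-2-[(2E)-4-hydroxy-4-methylpent-2-en-1-yl]-2-methyl-2H-chromen-6-yl]-3-phenylprop-2-en-1-one | CC(C)(O)/C=C/C[C@@]1(C)C=Cc2c(O)c(C(=O)/C=C/c3ccccc3)cc(O)c2O1 | target

## Summary

Total steps: 5. Longest linear sequence: 5 (1 → 2 → 4 → 6 → 9 → 11).

## Steps most likely to fail, with fallbacks

**Step 4 (oxidation, then enantioselective tautomerisation/oxa-6π).** Quinone 7 may resist acid-mediated enolisation, may close without the catalyst (low ee), or may decompose as a reactive acylquinone. The fallback sets out from 6 and returns at 9. Compound 6 is treated with DDQ (2.2 equiv) in benzene at rt. The first equivalent gives 7 and the second abstracts hydride from its doubly allylic CH2 (as in lapachol → dehydro-α-lapachone), and the resulting cation closes to racemic 6-[(E)-cinnamoyl]-2-methyl-2-(4-methylpent-3-en-1-yl)-2H-chromene-5,8-dione F1. Aqueous Na2S2O4/EtOAc reduces this to racemic (E)-1-[5,8-dihydroxy-2-methyl-2-(4-methylpent-3-en-1-yl)-2H-chromen-6-yl]-3-phenylprop-2-en-1-one F2. Preparative chiral-phase SFC then delivers the (S)-enantiomer 9.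

**Step 5 (Schenck ene on the free hydroquinone).** Singlet oxygen or the excited sensitiser may oxidise the electron-rich 5,8-dihydroxyarene instead of the olefin. The fallback sets out from 9 and returns at 11, using the quinone as a redox-protected form of the hydroquinone. DDQ (1.0 equiv, PhMe, 0 °C) gives (2S)-6-[(E)-cinnamoyl]-2-methyl-2-(4-methylpent-3-en-1-yl)-2H-chromene-5,8-dione F3, whose ring is inert to singlet oxygen. Photooxygenation (O2, methylene blue, CH2Cl2/MeCN, 660 nm, −20 °C) gives (2S)-6-[(E)-cinnamoyl]-2-[(2E)-4-hydroperoxy-4-methylpent-2-en-1-yl]-2-methyl-2H-chromene-5,8-dione F4. Aqueous Na2S2O4 then reduces both the hydroperoxide and the quinone to give 11.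

**Step 3 (direct C-geranylation).** O-Alkylation, bis-alkylation and air oxidation may leave little of 6. The fallback sets out from 4 (with 5) and returns at 6. Selective O-alkylation of the most acidic 4'-OH (5, K2CO3 1.0 equiv, acetone, rt, Ar) gives (E)-1-{4-[(2E)-3,7-dimethylocta-2,6-dien-1-yloxy]-2,5-dihydroxyphenyl}-3-phenylprop-2-en-1-one F5. Montmorillonite K10 (CH2Cl2, 0 °C) then promotes the [1,3] O→C shift of the geranyl group to the only free ortho carbon, C3', giving 6.

## Further compounds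

F1 | step 4 | rac-6-[(E)-cinnamoyl]-2-methyl-2-(4-methylpent-3-en-1-yl)-2H-chromene-5,8-dione | CC(C)=CCCC1(C)C=CC2=C(O1)C(=O)C=C(C(=O)/C=C/c3ccccc3)C2=O
F2 | step 4 | rac-(E)-1-[5,8-dihydroxy-2-methyl-2-(4-methylpent-3-en-1-yl)-2H-chromen-6-yl]-3-phenylprop-2-en-1-one | CC(C)=CCCC1(C)C=Cc2c(O)c(C(=O)/C=C/c3ccccc3)cc(O)c2O1
F3 | step 5 | (2S)-6-[(E)-cinnamoyl]-2-methyl-2-(4-methylpent-3-en-1-yl)-2H-chromene-5,8-dione | CC(C)=CCC[C@@]1(C)C=CC2=C(O1)C(=O)C=C(C(=O)/C=C/c3ccccc3)C2=O
F4 | step 5 | (2S)-6-[(E)-cinnamoyl]-2-[(2E)-4-hydroperoxy-4-methylpent-2-en-1-yl]-2-methyl-2H-chromene-5,8-dione | CC(C)(OO)/C=C/C[C@@]1(C)C=CC2=C(O1)C(=O)C=C(C(=O)/C=C/c3ccccc3)C2=O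
F5 | step 3 | (E)-1-{4-[(2E)-3,7-dimethylocta-2,6-dien-1-yloxy]-2,5-dihydroxyphenyl}-3-phenylprop-2-en-1-one | O=C(/C=C/c1ccccc1)c1cc(O)c(OC/C=C(\C)CCC=C(C)C)cc1O
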